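**Retrosynthetic overview**
1. Target ⇐ global hydrogenolysis of a tetra-O-benzyl flavone; benzyl masks 5-, 7-, 3'- and 6'-OH, and the three methyl ethers are carried from the fragments.
2. The pyranone (C) ring is the only ring built and is made last, by I2/DMSO oxidative cyclisation (O1–C2 bond) of a 2'-hydroxychalcone.
3. Key C–C bond (future C2–C3): Claisen–Schmidt aldol condensation of a fully substituted A-ring acetophenone with a 2,3,6-trioxygenated B-ring benzaldehyde.
4. A-ring ketone ⇐ phloroacetophenone by nuclear dibromination, 4,6-di-O-benzylation and Cu-catalysed double methoxylation.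
5. B-ring aldehyde ⇐ methoxyhydroquinone by bis-MOM protection, directed ortho-lithiation/formylation between OMe and OMOM, then MOM→benzyl exchange.

Assumption: the target is achiral (no stereocentre, free rotation about C2–C1'), so "single enantiomer" means the compound as drawn; the only stereo-element en route is the E-alkene of the chalcone, which disappears on cyclisation.

**Route**

Step 1
Reactants: 1 2,4,6-trihydroxyacetophenone (phloroacetophenone)
Product: 2 1-(3,5-dibromo-2,4,6-trihydroxyphenyl)ethanone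
Conditions: NBS (2.05 equiv), MeCN, 0 °C → rt
Reagents that add atoms: N-bromosuccinimide, O=C1CCC(=O)N1Br
Why: Electrophilic aromatic bromination of the very electron-rich phloroglucinol ring takes the only two free ring positions much faster than the H-bonded acetyl group is α-brominated.

Step 2
Reactants: 2 1-(3,5-dibromo-2,4,6-trihydroxyphenyl)ethanone
Product: 3 1-[2,4-bis(benzyloxy)-3,5-dibromo-6-hydroxyphenyl]ethanone
Conditions: BnBr (2.1 equiv), K2CO3 (2.2 equiv), DMF, rt → 40 °C
Reagents that add atoms: benzyl bromide, BrCc1ccccc1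
Why: Williamson etherification alkylates the para-OH and one ortho-OH, the last ortho-OH is deactivated by its hydrogen bond to the ketone, and the bromines block C-benzylation.

Step 3
Reactants: 3 1-[2,4-bis(benzyloxy)-3,5-dibromo-6-hydroxyphenyl]ethanone
Product: 4 1-[2,4-bis(benzyloxy)-6-hydroxy-3,5-dimethoxyphenyl]ethanone
Conditions: NaOMe (8 equiv, 25% in MeOH), CuBr (0.3 equiv), DMF, 105 °C, N2; then aq. HCl
Reagents that add atoms: sodium methoxide, [Na+].[O-]C
Why: Cu(I)-catalysed Ullmann-type methoxylation is the standard way to turn ortho-oxygenated aryl bromides into aryl methyl ethers, and benzyl ethers and the hindered ketone are inert to methoxide.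

Step 4
Reactants: 5 2-methoxybenzene-1,4-diol (methoxyhydroquinone)
Product: 6 2-methoxy-1,4-bis(methoxymethoxy)benzene
Conditions: MOMCl (2.5 equiv), i-Pr2NEt (3 equiv), CH2Cl2, 0 °C → rt
Reagents that add atoms: chloromethyl methyl ether, COCCl
Why: O-alkylation with the reactive α-chloro ether protects both phenols as MOM ethers, which are strong ortho-directing groups for the next step.

Step 5
Reactants: 6 2-methoxy-1,4-bis(methoxymethoxy)benzene
Product: 9 2-methoxy-3,6-bis(methoxymethoxy)benzaldehyde, via aryllithium 7 (not isolated), via lithium hemiaminal alkoxide 8 (not isolated)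
Conditions: n-BuLi (1.2 equiv), THF, 0 °C, 1 h; DMF (2 equiv), −78 °C → rt; H2O
Reagents that add atoms: N,N-dimethylformamide, CN(C)C=O; n-butyllithium, [Li]CCCC (supplies only the lithium of 7 and 8)
Why: Directed ortho-metalation removes the proton flanked by OMe and OMOM (cooperative coordination makes it the most acidic), and DMF formylates the aryllithium.

Step 6
Reactants: 9 2-methoxy-3,6-bis(methoxymethoxy)benzaldehyde
Product: 10 3,6-dihydroxy-2-methoxybenzaldehyde
Conditions: conc. HCl (cat.), MeOH, 50 °C, N2; then H2O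
Reagents that add atoms: none
Why: Acid-catalysed acetal exchange cleaves both MOM ethers while the aryl methyl ether and the aldehyde survive.

Step 7
Reactants: 10 3,6-dihydroxy-2-methoxybenzaldehyde
Product: 11 3,6-bis(benzyloxy)-2-methoxybenzaldehyde
Conditions: BnBr (2.4 equiv), K2CO3 (3 equiv), DMF, 60 °C, N2
Reagents that add atoms: benzyl bromide, BrCc1ccccc1
Why: Williamson benzylation gives ethers that survive base, iodine and heat, so the B-ring ortho-oxygen stays masked until the neutral final deprotection.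

Step 8
Reactants: 4 1-[2,4-bis(benzyloxy)-6-hydroxy-3,5-dimethoxyphenyl]ethanone; 11 3,6-bis(benzyloxy)-2-methoxybenzaldehyde
Product: 13 (E)-1-[2,4-bis(benzyloxy)-6-hydroxy-3,5-dimethoxyphenyl]-3-[3,6-bis(benzyloxy)-2-methoxyphenyl]prop-2-en-1-one, via β-hydroxy ketone 12 (not isolated)
Conditions: KOH (50% aq., 10 equiv), EtOH/THF, rt, 24–48 h; then cold 1 M HCl
Reagents that add atoms: none
Why: In this Claisen–Schmidt crossed aldol condensation only the methyl ketone can enolise and only the aldehyde is electrophilic, and E1cB dehydration gives the thermodynamic E-enone, so no stereocentre is kept.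

Step 9
Reactants: 13 (E)-1-[2,4-bis(benzyloxy)-6-hydroxy-3,5-dimethoxyphenyl]-3-[3,6-bis(benzyloxy)-2-methoxyphenyl]prop-2-en-1-one
Product: 15 5,7-bis(benzyloxy)-2-[3,6-bis(benzyloxy)-2-methoxyphenyl]-6,8-dimethoxy-4H-chromen-4-one, via flavanone 14 (not isolated)
Conditions: I2 (0.1 equiv), DMSO, 120 °C, 3 h; aq. Na2S2O3
Reagents that add atoms: none
Why: I2/DMSO oxidative cyclisation proceeds by 6-endo oxa-Michael closure, α-iodination and HI loss with DMSO re-oxidising HI; only the A ring has a free ortho-OH, so a single flavone can form.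

Step 10
Reactants: 15 5,7-bis(benzyloxy)-2-[3,6-bis(benzyloxy)-2-methoxyphenyl]-6,8-dimethoxy-4H-chromen-4-one
Product: 16 5,7,3',6'-tetrahydroxy-6,8,2'-trimethoxyflavone
Conditions: H2 (1 atm), 10% Pd/C, THF/MeOH, rt; filter and concentrate under N2
Reagents that add atoms: none
Why: Pd-catalysed hydrogenolysis cleaves all four aryl benzyl ethers under neutral conditions that leave the flavone C2=C3 bond intact and avoid acid- or base-induced pyranone opening and recyclisation onto the 6'-OH.

**Compound list**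
1 | 2,4,6-trihydroxyacetophenone | CC(=O)c1c(O)cc(O)cc1O | starting material
2 | 1-(3,5-dibromo-2,4,6-trihydroxyphenyl)ethanone | CC(=O)c1c(O)c(Br)c(O)c(Br)c1O | intermediate
3 | 1-[2,4-bis(benzyloxy)-3,5-dibromo-6-hydroxyphenyl]ethanone | CC(=O)c1c(O)c(Br)c(OCc2ccccc2)c(Br)c1OCc1ccccc1 | intermediate
4 | 1-[2,4-bis(benzyloxy)-6-hydroxy-3,5-dimethoxyphenyl]ethanone | CC(=O)c1c(O)c(OC)c(OCc2ccccc2)c(OC)c1OCc1ccccc1 | intermediate
5 | 2-methoxybenzene-1,4-diol (methoxyhydroquinone) | COc1cc(O)ccc1O | starting material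
6 | 2-methoxy-1,4-bis(methoxymethoxy)benzene | COCOc1ccc(OCOC)c(OC)c1 | intermediate
7 | [2-methoxy-3,6-bis(methoxymethoxy)phenyl]lithium | [Li]c1c(OC)c(OCOC)ccc1OCOC | intermediate
8 | lithium (dimethylamino)[2-methoxy-3,6-bis(methoxymethoxy)phenyl]methanolate (racemic) | [Li]OC(N(C)C)c1c(OCOC)ccc(OCOC)c1OC | intermediate
9 | 2-methoxy-3,6-bis(methoxymethoxy)benzaldehyde | COCOc1ccc(OCOC)c(OC)c1C=O | intermediate
10 | 3,6-dihydroxy-2-methoxybenzaldehyde | COc1c(O)ccc(O)c1C=O | intermediate
11 | 3,6-bis(benzyloxy)-2-methoxybenzaldehyde | COc1c(OCc2ccccc2)ccc(OCc2ccccc2)c1C=O | intermediate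
12 | 1-[2,4-bis(benzyloxy)-6-hydroxy-3,5-dimethoxyphenyl]-3-[3,6-bis(benzyloxy)-2-methoxyphenyl]-3-hydroxypropan-1-one (racemic) | COc1c(OCc2ccccc2)ccc(OCc2ccccc2)c1C(O)CC(=O)c1c(O)c(OC)c(OCc2ccccc2)c(OC)c1OCc1ccccc1 | intermediate
13 | (E)-1-[2,4-bis(benzyloxy)-6-hydroxy-3,5-dimethoxyphenyl]-3-[3,6-bis(benzyloxy)-2-methoxyphenyl]prop-2-en-1-one | COc1c(OCc2ccccc2)ccc(OCc2ccccc2)c1/C=C/C(=O)c1c(O)c(OC)c(OCc2ccccc2)c(OC)c1OCc1ccccc1 | intermediate
14 | 5,7-bis(benzyloxy)-2-[3,6-bis(benzyloxy)-2-methoxyphenyl]-6,8-dimethoxychroman-4-one (racemic) | COc1c(OCc2ccccc2)ccc(OCc2ccccc2)c1C1CC(=O)c2c(OCc3ccccc3)c(OC)c(OCc3ccccc3)c(OC)c2O1 | intermediate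
15 | 5,7-bis(benzyloxy)-2-[3,6-bis(benzyloxy)-2-methoxyphenyl]-6,8-dimethoxy-4H-chromen-4-one | COc1c(OCc2ccccc2)ccc(OCc2ccccc2)c1-c1cc(=O)c2c(OCc3ccccc3)c(OC)c(OCc3ccccc3)c(OC)c2o1 | intermediate
16 | 5,7,3',6'-tetrahydroxy-6,8,2'-trimethoxyflavone | COc1c(O)ccc(O)c1-c1cc(=O)c2c(O)c(OC)c(O)c(OC)c2o1 | target

**Totals**
Total step count: 10. Longest linear sequence: 7 steps (5 → 6 → 9 → 10 → 11 → 13 → 15 → 16; steps 4–10).

**Steps most likely to fail, with fallbacks**

Step 3 (double Ullmann methoxylation of two bromides each flanked by two oxygen substituents; risk of stalling at the mono-ether or of hydrodebromination). The fallback sets out from 3 and comes back at 15: the bromines are carried forward and the methoxy groups are put on the flavone nucleus instead. Ketone 3 is condensed with aldehyde 11 (KOH, EtOH/THF, rt) to give (E)-1-[2,4-bis(benzyloxy)-3,5-dibromo-6-hydroxyphenyl]-3-[3,6-bis(benzyloxy)-2-methoxyphenyl]prop-2-en-1-one F1. Cyclisation with cat. I2 in DMSO at 120 °C gives 5,7-bis(benzyloxy)-2-[3,6-bis(benzyloxy)-2-methoxyphenyl]-6,8-dibromo-4H-chromen-4-one F2. NaOMe/CuBr in DMF–MeOH at 100 °C then replaces both bromides to give 15. The aryl bromides of the electron-poorer chromone are better partners for copper-mediated substitution, and any methoxide opening of the pyranone is reversed on acidic work-up and can only reclose to 15 because the B-ring ortho-oxygen is benzylated.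

Step 9 (I2/DMSO oxidative cyclisation; risk of slow closure onto the di-ortho-substituted B ring, HI-induced debenzylation or ring iodination). The fallback sets out from 11 (with 4 as partner) and comes back at 15, and it needs no oxidation of the C ring because the oxidation level is brought in by an acyl fragment. Aldehyde 11 is oxidised (NaClO2, NaH2PO4, 2-methyl-2-butene, t-BuOH/H2O) to 3,6-bis(benzyloxy)-2-methoxybenzoic acid F3. Oxalyl chloride with cat. DMF in CH2Cl2 gives 3,6-bis(benzyloxy)-2-methoxybenzoyl chloride F4. The dilithium dianion of 4 (LiHMDS 3.2 equiv, THF, −78 °C) is C-acylated by F4 in a crossed Claisen condensation to give 1-[2,4-bis(benzyloxy)-6-hydroxy-3,5-dimethoxyphenyl]-3-[3,6-bis(benzyloxy)-2-methoxyphenyl]propane-1,3-dione F5. Mild cyclodehydration (cat. TsOH, toluene, 80 °C) closes the only free phenol onto the B-side carbonyl and gives 15. This also bypasses step 8 should the aldol condensation of the two hindered partners be sluggish.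

Step 2 (selective 4,6-di-O-benzylation; risk of mono-/tri-ether mixtures). The fallback sets out from 2 and comes back at 3, replacing selective protection by exhaustive protection and chelation-controlled deprotection. Compound 2 is fully benzylated (BnBr 3.5 equiv, K2CO3, DMF, 60 °C) to 1-[2,4,6-tris(benzyloxy)-3,5-dibromophenyl]ethanone F6. MgBr2·OEt2 (1.2 equiv, toluene/Et2O, 80 °C) then cleaves one of the two equivalent benzyl ethers ortho to the carbonyl through a six-membered magnesium chelate and gives 3.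

**Further compounds**
F1 | step 3 | (E)-1-[2,4-bis(benzyloxy)-3,5-dibromo-6-hydroxyphenyl]-3-[3,6-bis(benzyloxy)-2-methoxyphenyl]prop-2-en-1-one | COc1c(OCc2ccccc2)ccc(OCc2ccccc2)c1/C=C/C(=O)c1c(O)c(Br)c(OCc2ccccc2)c(Br)c1OCc1ccccc1
F2 | step 3 | 5,7-bis(benzyloxy)-2-[3,6-bis(benzyloxy)-2-methoxyphenyl]-6,8-dibromo-4H-chromen-4-one | COc1c(OCc2ccccc2)ccc(OCc2ccccc2)c1-c1cc(=O)c2c(OCc3ccccc3)c(Br)c(OCc3ccccc3)c(Br)c2o1
F3 | step 9 | 3,6-bis(benzyloxy)-2-methoxybenzoic acid | COc1c(OCc2ccccc2)ccc(OCc2ccccc2)c1C(=O)O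
F4 | step 9 | 3,6-bis(benzyloxy)-2-methoxybenzoyl chloride | COc1c(OCc2ccccc2)ccc(OCc2ccccc2)c1C(=O)Cl
F5 | step 9 | 1-[2,4-bis(benzyloxy)-6-hydroxy-3,5-dimethoxyphenyl]-3-[3,6-bis(benzyloxy)-2-methoxyphenyl]propane-1,3-dione | COc1c(OCc2ccccc2)ccc(OCc2ccccc2)c1C(=O)CC(=O)c1c(O)c(OC)c(OCc2ccccc2)c(OC)c1OCc1ccccc1
F6 | step 2 | 1-[2,4,6-tris(benzyloxy)-3,5-dibromophenyl]ethanone | CC(=O)c1c(OCc2ccccc2)c(Br)c(OCc2ccccc2)c(Br)c1OCc1ccccc1
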